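83.3 h is the number to carry through these flasks: the cross clock, which is the pseudo-first-order lifetime of starting material against second substrate held at its full charge.

the same everywhere: starting material 0.050 M; time 25 h

| flask | reagent | second substrate | temperature | remark |
|---|---|---|---|---|
| green | 0.0300 M (fed, over 10 h) | 0.100 M | 80 °C | all else is in the flask from the start; the feed brings no volume worth counting |
| red | 0.0300 M (fed, over 10 h) | 0.100 M |  | the addition at 40 °C, then warmed to 80 °C; the feed brings no volume worth counting |
| blue | 0.0300 M | 0.100 M | 80 °C | everything together at the start |
| amber | 0.0300 M | 0.100 M (in portions, 4, over 10 h) | 80 °C | first portion at the start, last at 10 h |
1. the flask with the highest share of target in target plus cross product ("all alike" if they lie within 1.5 percentage points) (green / red / blue / amber / all alike)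
2. share of target in target plus cross product at the end, green
3. share of target in target plus cross product at the end, red
4. share of target in target plus cross product at the end, blue
5. share of target in target plus cross product at the end, amber
- for target the idle adduct is counted in
- at 80 °C the constants are as listed, elsewhere as the activation energies and enthalpies make them

Reagent turns starting material into target and second substrate into second product. Starting material and second substrate give cross product without reagent. Reagent and target stand in balance with idle adduct, and target slowly gives over-reaction product. Here is my own ladder, fastest rung first.

1. The adduct balance is kept at every moment. K times c(reagent) is 1.7 at the start of blue, so I treat idle adduct as a store of reagent, and target is counted with it.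

2. In blue, reagent has a lifetime of 4.76 h, shorter than the run and much shorter than the cross clock. Reagent is the limiting reagent, so I count its charge as reacted. By the starting rates, target takes 42.9% of it, which gives 0.0129 M.

3. Cross product needs no reagent, so I reckon it apart. Its rate falls during the run as reagent uses up both substrates, so I take one rough rate for the whole run. With c(starting material) and c(second substrate) lowered by what reagent took, I estimate 0.00923 M for blue, and its share is 58.2%.

4. Free target has a half-life of 220 d, long against the run, so I drop over-reaction.

5. In amber, c(second substrate) averages half its charge during dosing, so target takes 60.0% of reagent, or 0.0180 M. The cross clock also runs at half speed for those hours, which gives 0.00699 M and a share of 72.0%. My reckoning stops at these two flasks.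

The forecast gives 53.3% for green, 63.6% for red, 56.7% for blue and 68.2% for amber, and names amber, on the grounds that “low early second substrate favours target and suppresses cross product”. My two shares lie above its values, and both of us put amber over blue.

    starting material + reagent → target (k1 = 1.8 /M/h, Ea1 = 62.0 kJ/mol)
    second substrate + reagent → second product (k2 = 1.2 /M/h, Ea2 = 79.0 kJ/mol)
    starting material + second substrate → cross product (k3 = 0.12 /M/h, Ea3 = 84.0 kJ/mol)
    reagent + target ⇌ idle adduct, settled at all times (K4 = 56 /M, ΔH4 = −4.00 kJ/mol)
    target → over-reaction product (k5 = 1.3 × 10⁻⁴ /h, Ea5 = 129 kJ/mol)
    (constants at 80 °C)

The simulation puts amber highest at 68.2%, against 52.9% for green, 64.1% for red and 56.6% for blue. At 25.0 h, amber still holds 56.1% of its starting material, with reagent at 4.80% of its charge. The cross clock fits 3.00 times into 250 h, and amber left that long reads 34.3%.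

Now take a second flask: amber charged with 0.12 M of reagent. Held at that charge, reagent gives starting material a lifetime of 4.63 h, much shorter than the cross clock, so the clock claims about 5.56% of the starting material. The simulation gives 4.19% as cross product and a share of 95.1%.

Its constants were drawn at random within sensible limits; the result is computed.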